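**Retrosynthetic overview**

1. Target 35 ⇒ tert-butyl ester 34. The diosphenol comes from C2 hydroxylation and oxidation of the C3 ketone, and the C3 ketone from allylic oxidation next to the C4=C18 methylene (27). The enoate 27 comes from a C12–C13 Negishi coupling of iodide 23 with enol triflate 25.
2. Feature used: C5 is a quaternary, cis-fused ring-fusion carbon bonded directly to C4, the ring A carbon that carries the exocyclic C18 methylene. A C4 bromoalkene hung from C10 on the C1–C3 tether can therefore be added to C5 of a ring B C5=C6 enone (C7 ketone), which forms C4–C5 and closes ring A with the methylene in place (20 ⇒ 19).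
3. 19 ⇒ ring B enone 8 by three conjugate additions (C20 methyl, then vinyl anti to the C10 chain for quaternary C9, then C19 methyl) and three dehydrogenations. 8 ⇒ aldehyde 5 and ethyl vinyl ketone by an organocatalytic Michael addition (sets C10) and aldol condensation.
4. Ring order: ring B first (step 4), ring A second (step 12). C7 is reduced and the side chain attached only after the bicycle exists.

Key step: step 12

Remark: clerodane numbering is used throughout (ring A = C1–C5, C10; ring B = C5–C10; methyls C17, C19, C20 on C8, C5, C9; side chain C11–C16); the carbinol centres at C3 (28) and C2 (31, 32) form as epimer mixtures and become sp2 again.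
Remark: the sense of induction in step 3 is assigned from the usual shielding model for diarylprolinol ether enamines; the enantiomeric catalyst would be used if the opposite sense were found.

**Step 1**
Reactants: 1 2-(3-chloropropyl)-1,3-dioxolane; 2 2,3-dibromoprop-1-ene
Product: 4 2-(5-bromohex-5-en-1-yl)-1,3-dioxolane, via Grignard reagent 3 (not isolated)
Conditions: Mg, BrCH2CH2Br (cat.), THF, reflux; then 2 (1.5 equiv), CuI (5 mol%), THF, −20 → 0 °C
Reagents that add atoms: none
Why: Copper-catalysed allylic substitution of the alkyl Grignard reagent on the allylic bromide of 2 (SN2 and SN2' attack give the same 2-bromoalkene), with the vinylic C–Br bond and the acetal inert.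

**Step 2**
Reactants: 4 2-(5-bromohex-5-en-1-yl)-1,3-dioxolane
Product: 5 6-bromohept-6-enal
Conditions: 1 M HCl, THF, rt
Reagents that add atoms: water, O
Why: Acid-catalysed acetal hydrolysis frees the aldehyde, and the 2-bromoalkene is stable to dilute aqueous acid.

**Step 3**
Reactants: 5 6-bromohept-6-enal; 6 pent-1-en-3-one (ethyl vinyl ketone)
Product: 7 (2S)-2-(4-bromopent-4-en-1-yl)-5-oxoheptanal
Conditions: (R)-2-[diphenyl(trimethylsilyloxy)methyl]pyrrolidine (5 mol%), ethyl 3,4-dihydroxybenzoate (20 mol%), 6 (1.5 equiv), neat, 4 °C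
Reagents that add atoms: none
Why: Enamine-catalysed asymmetric Michael addition of an aldehyde to a vinyl ketone, in which the E-enamine of 5 is attacked on the face away from the diphenyl(silyloxy)methyl group so that the (R)-catalyst should set C10 as S, the catechol activating the enone by hydrogen bonding.

**Step 4**
Reactants: 7 (2S)-2-(4-bromopent-4-en-1-yl)-5-oxoheptanal
Product: 8 (4S)-4-(4-bromopent-4-en-1-yl)-2-methylcyclohex-2-en-1-one
Conditions: LiOH (0.1 equiv), i-PrOH, rt
Reagents that add atoms: none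
Why: Intramolecular aldol condensation closes ring B, since the only enolate that can form a six-membered ring is that of the ethyl ketone CH2 (C8) attacking the aldehyde carbon (C9), and the mild catalytic base should leave the γ-stereocentre C10 intact.

**Step 5**
Reactants: 8 (4S)-4-(4-bromopent-4-en-1-yl)-2-methylcyclohex-2-en-1-one
Product: 9 {[(3R,4S)-4-(4-bromopent-4-en-1-yl)-2,3-dimethylcyclohex-1-en-1-yl]oxy}trimethylsilane
Conditions: Me2CuLi (from MeLi and CuI), TMSCl, THF, −78 °C; Et3N, aq NaHCO3 work-up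
Reagents that add atoms: methyllithium, C[Li] (used as lithium dimethylcuprate, [Li+].C[Cu-]C); chlorotrimethylsilane, C[Si](C)(C)Cl
Why: Chlorosilane-accelerated cuprate conjugate addition places the C20 methyl on C9 anti to the C10 chain and traps the enolate regiospecifically as the tetrasubstituted silyl enol ether, the C9 centre being flattened again in step 6.

**Step 6**
Reactants: 9 {[(3R,4S)-4-(4-bromopent-4-en-1-yl)-2,3-dimethylcyclohex-1-en-1-yl]oxy}trimethylsilane
Product: 10 (4S)-4-(4-bromopent-4-en-1-yl)-2,3-dimethylcyclohex-2-en-1-one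
Conditions: Pd(OAc)2 (1.05 equiv), MeCN, rt
Reagents that add atoms: none
Why: Saegusa–Ito dehydrogenation, in which the divalent palladium enolate at C8 loses the syn β-hydrogen on C9 to give the conjugated tetrasubstituted endocyclic enone, divalent palladium not inserting into the C–Br bond.

**Step 7**
Reactants: 10 (4S)-4-(4-bromopent-4-en-1-yl)-2,3-dimethylcyclohex-2-en-1-one; 11 vinylmagnesium bromide
Product: 12 {[(3R,4S)-4-(4-bromopent-4-en-1-yl)-3-ethenyl-2,3-dimethylcyclohex-1-en-1-yl]oxy}trimethylsilane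
Conditions: 11 (3 equiv), CuBr·SMe2 (20 mol%), TMSCl, HMPA, THF, −78 → −40 °C
Reagents that add atoms: chlorotrimethylsilane, C[Si](C)(C)Cl
Why: Copper-catalysed, chlorosilane-accelerated conjugate addition of a vinyl Grignard reagent to a β,β-disubstituted enone, with axial attack anti to the C10 chain building quaternary C9 (vinyl, the future C11–C12, trans to the tether and C20 cis to it) and the enolate kept as the silyl enol ether to mask C7 in step 8.

**Step 8**
Reactants: 12 {[(3R,4S)-4-(4-bromopent-4-en-1-yl)-3-ethenyl-2,3-dimethylcyclohex-1-en-1-yl]oxy}trimethylsilane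
Product: 14 (2S,3R,4S)-4-(4-bromopent-4-en-1-yl)-3-(2-hydroxyethyl)-2,3-dimethylcyclohexan-1-one, via alkylborane 13 (not isolated)
Conditions: 9-BBN, THF, 0 °C → rt; then NaOH, H2O2, 0 °C; then 1 M HCl, THF, 0 °C
Reagents that add atoms: hydrogen peroxide, OO
Why: Anti-Markovnikov hydroboration–oxidation in which 9-BBN takes the monosubstituted vinyl group in preference to the electron-poor 2-bromoalkene and the tetrasubstituted silyl enol ether, after which cleavage of the enol ether protonates C8 opposite the pseudoaxial C20 methyl and should give the 8,9-cis-dimethyl ketone, which is also expected to be the more stable epimer (C17 equatorial) so that any 8-epimer can be equilibrated with NaOMe in MeOH and recycled.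

**Step 9**
Reactants: 14 (2S,3R,4S)-4-(4-bromopent-4-en-1-yl)-3-(2-hydroxyethyl)-2,3-dimethylcyclohexan-1-one
Product: 15 (2S,3R,4S)-3-[2-(benzyloxy)ethyl]-4-(4-bromopent-4-en-1-yl)-2,3-dimethylcyclohexan-1-one
Conditions: BnOC(=NH)CCl3, TfOH (cat.), CH2Cl2–cyclohexane, 0 °C → rt
Reagents that add atoms: benzyl 2,2,2-trichloroacetimidate, ClC(Cl)(Cl)C(=N)OCc1ccccc1
Why: Acid-catalysed O-benzylation with the trichloroacetimidate avoids an alkoxide base that could enolise C7 and epimerise C8, and the benzyl ether survives the enolate and palladium steps and is removed in the dissolving-metal step 13.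

**Step 10**
Reactants: 15 (2S,3R,4S)-3-[2-(benzyloxy)ethyl]-4-(4-bromopent-4-en-1-yl)-2,3-dimethylcyclohexan-1-one
Product: 17 (4S,5R,6S)-5-[2-(benzyloxy)ethyl]-4-(4-bromopent-4-en-1-yl)-5,6-dimethylcyclohex-2-en-1-one, via lithium enolate 16 (not isolated)
Conditions: LiN(i-Pr)2 (1.1 equiv), THF, −78 °C; then PhS(Cl)=N-t-Bu, −78 °C
Reagents that add atoms: none
Why: Mukaiyama dehydrogenation, in which kinetic deprotonation takes the C6 methylene and not the hindered C8 methine, the enolate is sulfenylated by N-tert-butylbenzenesulfinimidoyl chloride and the adduct eliminates toward C5 at low temperature, giving the C5=C6 enone without touching C8.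

**Step 11**
Reactants: 17 (4S,5R,6S)-5-[2-(benzyloxy)ethyl]-4-(4-bromopent-4-en-1-yl)-5,6-dimethylcyclohex-2-en-1-one
Product: 19 (4S,5R,6S)-5-[2-(benzyloxy)ethyl]-4-(4-bromopent-4-en-1-yl)-3,5,6-trimethylcyclohex-2-en-1-one, via lithium enolate 18 (not isolated)
Conditions: Me2CuLi (from MeLi and CuI), Et2O–THF, −78 °C; then PhS(Cl)=N-t-Bu, −78 °C
Reagents that add atoms: methyllithium, C[Li] (used as lithium dimethylcuprate, [Li+].C[Cu-]C)
Why: Cuprate conjugate addition puts the C19 methyl on C5 and the regiospecific C6 enolate is dehydrogenated in the same flask by the sulfinimidoyl chloride (one-pot β-alkylation of an enone), so the transient C5 configuration is irrelevant and the bromoalkene should not couple with the cuprate at −78 °C.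

**Step 12**
Reactants: 19 (4S,5R,6S)-5-[2-(benzyloxy)ethyl]-4-(4-bromopent-4-en-1-yl)-3,5,6-trimethylcyclohex-2-en-1-one
Product: 20 (3S,4R,4aR,8aS)-4-[2-(benzyloxy)ethyl]-3,4,8a-trimethyl-8-methylideneoctahydronaphthalen-2(1H)-one
Conditions: Pd(OAc)2 (10 mol%), PPh3 (30 mol%), HCO2Na (2 equiv), Bu4NCl, DMF, 80 °C
Reagents that add atoms: none
Why: Zerovalent palladium formed from Pd(OAc)2 and PPh3 inserts into the C4–Br bond, the divalent alkenylpalladium adds syn across C5=C6 with C4 going to C5 and palladium to C6, and because C5 then bears no hydrogen the C6 palladium enolate cannot undergo β-hydride elimination and is reduced by formate (loss of CO2, C6–H formed); this is the intramolecular reductive Heck reaction (alkenylpalladium conjugate addition) known for β-substituted cycloalkenones. Ring A (C1–C5, C10) closes in the 6-exo-trig mode. The new quaternary stereocentre C5 is controlled by C10, because the three-carbon tether can reach C5 only on its own face, so C4 ends cis to C1 and C19 cis to H10 (cis ring fusion). The step needs attack at C5 (6-exo) and not at C6 (7-endo), which the β-regiochemistry of enone carbopalladation and the ring size both secure, and it needs cyclisation to outrun formate reduction of the alkenylpalladium, which sparingly soluble HCO2Na and the chloride additive favour. The bromoalkene carbon becomes C4 with the C18 methylene already in place, C7 stays a ketone, and the weakly basic medium should leave the C8 centre next to it unchanged.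

**Step 13**
Reactants: 20 (3S,4R,4aR,8aS)-4-[2-(benzyloxy)ethyl]-3,4,8a-trimethyl-8-methylideneoctahydronaphthalen-2(1H)-one
Product: 21 (2S,3S,4R,4aR,8aS)-4-(2-hydroxyethyl)-3,4,8a-trimethyl-8-methylidenedecahydronaphthalen-2-ol
Conditions: Li, NH3(l), THF, t-BuOH, −78 °C; NH4Cl
Reagents that add atoms: none
Why: Dissolving-metal (Birch-type) reduction gives the thermodynamically preferred equatorial 7S alcohol, since an axial C7–O bond would be 1,3-diaxial to both C4 and C20 (the same groups block axial hydride delivery, so hydride reagents would give the wrong epimer), and the same conditions cleave the benzyl ether while the isolated methylene is not reduced.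

**Step 14**
Reactants: 21 (2S,3S,4R,4aR,8aS)-4-(2-hydroxyethyl)-3,4,8a-trimethyl-8-methylidenedecahydronaphthalen-2-ol
Product: 22 (2S,3S,4R,4aR,8aS)-4-(2-iodoethyl)-3,4,8a-trimethyl-8-methylidenedecahydronaphthalen-2-ol
Conditions: I2, PPh3, imidazole, CH2Cl2, 0 °C
Reagents that add atoms: iodine, II
Why: Appel-type iodination selects the primary C12 hydroxyl over the secondary C7 hydroxyl, and ether formation between O7 and C12 would need the disfavoured diaxial conformer of ring B.

**Step 15**
Reactants: 22 (2S,3S,4R,4aR,8aS)-4-(2-iodoethyl)-3,4,8a-trimethyl-8-methylidenedecahydronaphthalen-2-ol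
Product: 23 (2S,3S,4R,4aR,8aS)-4-(2-iodoethyl)-3,4,8a-trimethyl-8-methylidenedecahydronaphthalen-2-yl acetate
Conditions: Ac2O, DMAP (cat.), pyridine, 0 °C → rt
Reagents that add atoms: acetic anhydride, CC(=O)OC(C)=O
Why: Nucleophile-catalysed acylation of the equatorial secondary alcohol, the primary iodide being stable to pyridine over the short reaction time.

**Step 16**
Reactants: 24 tert-butyl acetoacetate
Product: 25 tert-butyl (2E)-3-{[(trifluoromethyl)sulfonyl]oxy}but-2-enoate
Conditions: Tf2O, 25% aq Me4NOH, hexane, 5 °C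
Reagents that add atoms: trifluoromethanesulfonic anhydride, O=S(=O)(OS(=O)(=O)C(F)(F)F)C(F)(F)F
Why: O-Sulfonylation of the β-keto ester enolate under biphasic conditions, where the non-chelating tetramethylammonium counter-ion favours the enolate with oxygen anti to the ester and hence the E enol triflate.

**Step 17**
Reactants: 23 (2S,3S,4R,4aR,8aS)-4-(2-iodoethyl)-3,4,8a-trimethyl-8-methylidenedecahydronaphthalen-2-yl acetate; 25 tert-butyl (2E)-3-{[(trifluoromethyl)sulfonyl]oxy}but-2-enoate
Product: 27 tert-butyl (5S,7S,8S,9R,10R,13E)-7-acetoxycleroda-4(18),13-dien-15-oate, via alkylzinc iodide 26 (not isolated)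
Conditions: Zn dust (activated with TMSCl and BrCH2CH2Br), LiCl, THF, 40 °C; then 25, PdCl2(dppf) (5 mol%; dppf = 1,1'-bis(diphenylphosphino)ferrocene), THF, 50 °C
Reagents that add atoms: none
Why: Zinc insertion into the primary C12–I bond tolerates the acetate, and the sp3–sp2 Negishi coupling with the enol triflate forms C12–C13 with retention of alkene geometry, giving the 13E enoate.

**Step 18**
Reactants: 27 tert-butyl (5S,7S,8S,9R,10R,13E)-7-acetoxycleroda-4(18),13-dien-15-oate
Product: 28 tert-butyl (13E)-7-acetoxy-3-hydroxycleroda-4(18),13-dien-15-oate (C3 epimers)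
Conditions: SeO2 (0.5 equiv), t-BuOOH, CH2Cl2, rt
Reagents that add atoms: selenium dioxide, O=[Se]=O; tert-butyl hydroperoxide, CC(C)(C)OO
Why: Riley allylic oxidation, in which an ene reaction at the C18 terminus and a [2,3]-sigmatropic shift return the double bond to C4=C18 and oxygenate C3, the only allylic C–H position of the electron-rich 1,1-disubstituted alkene (C5 is quaternary), while the electron-poor enoate is not attacked.

**Step 19**
Reactants: 28 tert-butyl (13E)-7-acetoxy-3-hydroxycleroda-4(18),13-dien-15-oate (C3 epimers)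
Product: 29 tert-butyl (5S,7S,8S,9R,10R,13E)-7-acetoxy-3-oxocleroda-4(18),13-dien-15-oate
Conditions: Dess–Martin periodinane, NaHCO3, CH2Cl2, rt
Reagents that add atoms: none
Why: Dess–Martin oxidation of the allylic alcohol converges both C3 epimers, and any enone already formed in step 18, on the α-methylene ketone under non-basic conditions.

**Step 20**
Reactants: 29 tert-butyl (5S,7S,8S,9R,10R,13E)-7-acetoxy-3-oxocleroda-4(18),13-dien-15-oate
Product: 30 tert-butyl (5S,7S,8S,9R,10R,13E)-7-acetoxy-3-[(trimethylsilyl)oxy]cleroda-2,4(18),13-trien-15-oate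
Conditions: TMSOTf, i-Pr2NEt, CH2Cl2, −78 → 0 °C
Reagents that add atoms: trimethylsilyl trifluoromethanesulfonate, C[Si](C)(C)OS(=O)(=O)C(F)(F)F
Why: Soft enolisation, in which C2 carries the only α-hydrogens of the C3 ketone and the silyl triflate with a hindered amine enolises the ketone far faster than the acetate or the tert-butyl enoate, giving the 2-silyloxy diene without a strong base.

**Step 21**
Reactants: 30 tert-butyl (5S,7S,8S,9R,10R,13E)-7-acetoxy-3-[(trimethylsilyl)oxy]cleroda-2,4(18),13-trien-15-oate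
Product: 32 tert-butyl (13E)-7-acetoxy-2-hydroxy-3-oxocleroda-4(18),13-dien-15-oate (C2 epimers), via silyloxy epoxide 31 (not isolated)
Conditions: DMDO, acetone–CH2Cl2, −78 → −20 °C; then citric acid, MeOH–H2O, 0 °C
Reagents that add atoms: dimethyldioxirane, CC1(C)OO1
Why: Rubottom oxidation, in which the electrophilic dioxirane epoxidises the most electron-rich double bond (the C2=C3 silyl enol ether) in preference to C4=C18 and C13=C14, and mild acid opens the silyloxy epoxide to the α-hydroxy ketone.

**Step 22**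
Reactants: 32 tert-butyl (13E)-7-acetoxy-2-hydroxy-3-oxocleroda-4(18),13-dien-15-oate (C2 epimers)
Product: 34 tert-butyl (5S,7S,8S,9R,10R,13E)-7-acetoxy-2-hydroxy-3-oxocleroda-1,4(18),13-trien-15-oate, via 2,3-dione 33 (not isolated)
Conditions: Dess–Martin periodinane, CH2Cl2, rt
Reagents that add atoms: none
Why: Dess–Martin oxidation of the acyloin gives the 2,3-dione, which can enolise only toward C1 and so gives the conjugated diosphenol.

**Step 23**
Reactants: 34 tert-butyl (5S,7S,8S,9R,10R,13E)-7-acetoxy-2-hydroxy-3-oxocleroda-1,4(18),13-trien-15-oate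
Product: 35 (5S,7S,8S,9R,10R,13E)-7-acetoxy-2-hydroxy-3-oxocleroda-1,4(18),13-trien-15-oic acid (CNP0192653.1)
Conditions: TFA, CH2Cl2, 0 °C
Reagents that add atoms: none
Why: Acidolysis of the tert-butyl ester (loss of 2-methylpropene) frees the acid without base or nucleophile, so the C7 acetate, the α-methylene ketone and the diosphenol should survive.

**Compound list**

1 | 2-(3-chloropropyl)-1,3-dioxolane | ClCCCC1OCCO1 | starting material
2 | 2,3-dibromoprop-1-ene | C=C(Br)CBr | starting material
3 | [3-(1,3-dioxolan-2-yl)propyl]magnesium chloride | Cl[Mg]CCCC1OCCO1 | intermediate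
4 | 2-(5-bromohex-5-en-1-yl)-1,3-dioxolane | C=C(Br)CCCCC1OCCO1 | intermediate
5 | 6-bromohept-6-enal | C=C(Br)CCCCC=O | intermediate
6 | pent-1-en-3-one (ethyl vinyl ketone) | C=CC(=O)CC | starting material
7 | (2S)-2-(4-bromopent-4-en-1-yl)-5-oxoheptanal | C=C(Br)CCC[C@H](C=O)CCC(=O)CC | intermediate
8 | (4S)-4-(4-bromopent-4-en-1-yl)-2-methylcyclohex-2-en-1-one | C=C(Br)CCC[C@H]1CCC(=O)C(C)=C1 | intermediate
9 | {[(3R,4S)-4-(4-bromopent-4-en-1-yl)-2,3-dimethylcyclohex-1-en-1-yl]oxy}trimethylsilane (3-methyl trans to the C4 chain) | C=C(Br)CCC[C@H]1CCC(O[Si](C)(C)C)=C(C)[C@@H]1C | intermediate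
10 | (4S)-4-(4-bromopent-4-en-1-yl)-2,3-dimethylcyclohex-2-en-1-one | C=C(Br)CCC[C@H]1CCC(=O)C(C)=C1C | intermediate
11 | vinylmagnesium bromide | C=C[Mg]Br | starting material
12 | {[(3R,4S)-4-(4-bromopent-4-en-1-yl)-3-ethenyl-2,3-dimethylcyclohex-1-en-1-yl]oxy}trimethylsilane (vinyl trans to the C4 chain) | C=C(Br)CCC[C@H]1CCC(O[Si](C)(C)C)=C(C)[C@]1(C)C=C | intermediate
13 | B-alkyl-9-borabicyclo[3.3.1]nonane from hydroboration of the vinyl group of 12 | C=C(Br)CCC[C@H]1CCC(O[Si](C)(C)C)=C(C)[C@]1(C)CCB2C3CCCC2CCC3 | intermediate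
14 | (2S,3R,4S)-4-(4-bromopent-4-en-1-yl)-3-(2-hydroxyethyl)-2,3-dimethylcyclohexan-1-one (C8 methyl, C9 methyl and C10 chain on one face) | C=C(Br)CCC[C@H]1CCC(=O)[C@@H](C)[C@]1(C)CCO | intermediate
15 | (2S,3R,4S)-3-[2-(benzyloxy)ethyl]-4-(4-bromopent-4-en-1-yl)-2,3-dimethylcyclohexan-1-one | C=C(Br)CCC[C@H]1CCC(=O)[C@@H](C)[C@]1(C)CCOCc2ccccc2 | intermediate
16 | lithium C6–C7 enolate of 15 | C=C(Br)CCC[C@H]1CC=C(O[Li])[C@@H](C)[C@]1(C)CCOCc2ccccc2 | intermediate
17 | (4S,5R,6S)-5-[2-(benzyloxy)ethyl]-4-(4-bromopent-4-en-1-yl)-5,6-dimethylcyclohex-2-en-1-one | C=C(Br)CCC[C@H]1C=CC(=O)[C@@H](C)[C@]1(C)CCOCc2ccccc2 | intermediate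
18 | lithium C6–C7 enolate of the C5 methyl adduct of 17 (C19 trans to the C10 chain) | C=C(Br)CCC[C@H]1[C@H](C)C=C(O[Li])[C@@H](C)[C@]1(C)CCOCc2ccccc2 | intermediate
19 | (4S,5R,6S)-5-[2-(benzyloxy)ethyl]-4-(4-bromopent-4-en-1-yl)-3,5,6-trimethylcyclohex-2-en-1-one | C=C(Br)CCC[C@H]1C(C)=CC(=O)[C@@H](C)[C@]1(C)CCOCc2ccccc2 | intermediate
20 | (3S,4R,4aR,8aS)-4-[2-(benzyloxy)ethyl]-3,4,8a-trimethyl-8-methylideneoctahydronaphthalen-2(1H)-one (cis-fused; clerodane 5S,8S,9R,10R) | C=C1CCC[C@@H]2[C@@](C)(CCOCc3ccccc3)[C@H](C)C(=O)C[C@]12C | intermediate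
21 | (2S,3S,4R,4aR,8aS)-4-(2-hydroxyethyl)-3,4,8a-trimethyl-8-methylidenedecahydronaphthalen-2-ol | C=C1CCC[C@@H]2[C@@](C)(CCO)[C@H](C)[C@@H](O)C[C@]12C | intermediate
22 | (2S,3S,4R,4aR,8aS)-4-(2-iodoethyl)-3,4,8a-trimethyl-8-methylidenedecahydronaphthalen-2-ol | C=C1CCC[C@@H]2[C@@](C)(CCI)[C@H](C)[C@@H](O)C[C@]12C | intermediate
23 | (2S,3S,4R,4aR,8aS)-4-(2-iodoethyl)-3,4,8a-trimethyl-8-methylidenedecahydronaphthalen-2-yl acetate | C=C1CCC[C@@H]2[C@@](C)(CCI)[C@H](C)[C@@H](OC(C)=O)C[C@]12C | intermediate
24 | tert-butyl acetoacetate | CC(=O)CC(=O)OC(C)(C)C | starting material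
25 | tert-butyl (2E)-3-{[(trifluoromethyl)sulfonyl]oxy}but-2-enoate | C/C(OS(=O)(=O)C(F)(F)F)=C\C(=O)OC(C)(C)C | intermediate
26 | alkylzinc iodide from 23 (C12–ZnI) | C=C1CCC[C@@H]2[C@@](C)(CC[Zn]I)[C@H](C)[C@@H](OC(C)=O)C[C@]12C | intermediate
27 | tert-butyl (5S,7S,8S,9R,10R,13E)-7-acetoxycleroda-4(18),13-dien-15-oate | C=C1CCC[C@@H]2[C@@](C)(CC/C(C)=C/C(=O)OC(C)(C)C)[C@H](C)[C@@H](OC(C)=O)C[C@]12C | intermediate
28 | tert-butyl (13E)-7-acetoxy-3-hydroxycleroda-4(18),13-dien-15-oate (C3 epimers) | C=C1C(O)CC[C@@H]2[C@@](C)(CC/C(C)=C/C(=O)OC(C)(C)C)[C@H](C)[C@@H](OC(C)=O)C[C@]12C | intermediate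
29 | tert-butyl (5S,7S,8S,9R,10R,13E)-7-acetoxy-3-oxocleroda-4(18),13-dien-15-oate | C=C1C(=O)CC[C@@H]2[C@@](C)(CC/C(C)=C/C(=O)OC(C)(C)C)[C@H](C)[C@@H](OC(C)=O)C[C@]12C | intermediate
30 | tert-butyl (5S,7S,8S,9R,10R,13E)-7-acetoxy-3-[(trimethylsilyl)oxy]cleroda-2,4(18),13-trien-15-oate | C=C1C(O[Si](C)(C)C)=CC[C@@H]2[C@@](C)(CC/C(C)=C/C(=O)OC(C)(C)C)[C@H](C)[C@@H](OC(C)=O)C[C@]12C | intermediate
31 | tert-butyl (13E)-7-acetoxy-2,3-epoxy-3-[(trimethylsilyl)oxy]cleroda-4(18),13-dien-15-oate (epoxide epimers) | C=C1C3(O[Si](C)(C)C)OC3C[C@@H]2[C@@](C)(CC/C(C)=C/C(=O)OC(C)(C)C)[C@H](C)[C@@H](OC(C)=O)C[C@]12C | intermediate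
32 | tert-butyl (13E)-7-acetoxy-2-hydroxy-3-oxocleroda-4(18),13-dien-15-oate (C2 epimers) | C=C1C(=O)C(O)C[C@@H]2[C@@](C)(CC/C(C)=C/C(=O)OC(C)(C)C)[C@H](C)[C@@H](OC(C)=O)C[C@]12C | intermediate
33 | tert-butyl (5S,7S,8S,9R,10R,13E)-7-acetoxy-2,3-dioxocleroda-4(18),13-dien-15-oate | C=C1C(=O)C(=O)C[C@@H]2[C@@](C)(CC/C(C)=C/C(=O)OC(C)(C)C)[C@H](C)[C@@H](OC(C)=O)C[C@]12C | intermediate
34 | tert-butyl (5S,7S,8S,9R,10R,13E)-7-acetoxy-2-hydroxy-3-oxocleroda-1,4(18),13-trien-15-oate | C=C1C(=O)C(O)=C[C@@H]2[C@@](C)(CC/C(C)=C/C(=O)OC(C)(C)C)[C@H](C)[C@@H](OC(C)=O)C[C@]12C | intermediate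
35 | (5S,7S,8S,9R,10R,13E)-7-acetoxy-2-hydroxy-3-oxocleroda-1,4(18),13-trien-15-oic acid (CNP0192653.1) | C=C1C(=O)C(O)=C[C@@H]2[C@@](C)(CC/C(C)=C/C(=O)O)[C@H](C)[C@@H](OC(C)=O)C[C@]12C | target

**Step count**

Total: 23 steps. Longest linear sequence: 22 steps (steps 1–15 and 17–23; step 16 prepares coupling partner 25).

**Steps most likely to fail, with fallbacks**

Step 12 (key step). The alkenylpalladium may be reduced by formate before it inserts (hydrodebromination). Carbopalladation of the β,β-disubstituted C5=C6 bond has to pass through the half-chair in which the C10 tether and the C8 methyl are both pseudoaxial, so insertion may be slow and the catalyst may decompose first. The fallback replaces organopalladium chemistry by a radical conjugate addition and sets out from 19. Bu3SnH and AIBN in benzene at 80 °C (slow addition, high dilution) generate the C4 alkenyl radical, which should close 6-exo-trig onto C5 of the enone. The resulting C6 α-keto radical takes hydrogen from the stannane, so the sequence comes back to the route at 20. It makes no compound outside the list (F0). The cis fusion is again enforced by delivery from C10.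

Step 7. Conjugate addition at the tetrasubstituted, γ-branched enone may be slow or incomplete, with competing 1,2-addition or enolisation by the Grignard reagent. The fallback sets out from 10 and uses a Lewis-acid-driven Hosomi–Sakurai allylation, which is less sensitive to steric hindrance. Allyltrimethylsilane and TiCl4 in CH2Cl2 at −78 °C should add allyl to C9 anti to the C10 chain and give (2S,3R,4S)-4-(4-bromopent-4-en-1-yl)-2,3-dimethyl-3-(prop-2-en-1-yl)cyclohexan-1-one F1. OsO4 (cat.) with NMO dihydroxylates the monosubstituted alkene in preference to the electron-poor bromoalkene and gives (2S,3R,4S)-4-(4-bromopent-4-en-1-yl)-3-(2,3-dihydroxypropyl)-2,3-dimethylcyclohexan-1-one F2. NaIO4 in THF–water cleaves the diol to 2-[(1R,2S,6S)-6-(4-bromopent-4-en-1-yl)-1,2-dimethyl-3-oxocyclohexyl]acetaldehyde F3. NaBH4 in EtOH–CH2Cl2 at −78 °C reduces the aldehyde in preference to the hindered ketone, and the sequence comes back to the route at 14.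

Step 6. β-Hydride elimination may go toward the C17 methyl and not C9, giving the exocyclic enone, and the zerovalent palladium released may insert into the C–Br bond. The fallback sets out from 9 and uses halogenation and dehydrohalogenation. NBS in THF at 0 °C converts the silyl enol ether into (3R,4S)-2-bromo-4-(4-bromopent-4-en-1-yl)-2,3-dimethylcyclohexan-1-one F4. Li2CO3 and LiBr in DMF at 110 °C eliminate HBr under thermodynamic control to the conjugated endocyclic enone, and the sequence comes back to the route at 10.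

**Further compounds**

F0 | step 12 | none | none
F1 | step 7 | (2S,3R,4S)-4-(4-bromopent-4-en-1-yl)-2,3-dimethyl-3-(prop-2-en-1-yl)cyclohexan-1-one | C=C(Br)CCC[C@H]1CCC(=O)[C@@H](C)[C@]1(C)CC=C
F2 | step 7 | (2S,3R,4S)-4-(4-bromopent-4-en-1-yl)-3-(2,3-dihydroxypropyl)-2,3-dimethylcyclohexan-1-one (carbinol epimers) | C=C(Br)CCC[C@H]1CCC(=O)[C@@H](C)[C@]1(C)CC(O)CO
F3 | step 7 | 2-[(1R,2S,6S)-6-(4-bromopent-4-en-1-yl)-1,2-dimethyl-3-oxocyclohexyl]acetaldehyde | C=C(Br)CCC[C@H]1CCC(=O)[C@@H](C)[C@]1(C)CC=O
F4 | step 6 | (3R,4S)-2-bromo-4-(4-bromopent-4-en-1-yl)-2,3-dimethylcyclohexan-1-one (C2 epimers) | C=C(Br)CCC[C@H]1CCC(=O)C(C)(Br)[C@@H]1C
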